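**Retrosynthetic overview** (carotane numbering: C1 quaternary C–CH3, C2 CH–OAc, C3 CH2, C4 carbinol with isopropyl, C5 ring-fusion CH, C6 CH–O-anisoyl, C7 CH2, C8(CH3)=C9, C10 CH2)
1. The target comes from O6 anisoylation and a hydroxyl-directed reduction of a trans-hydroazulenone aldol (C6 ketone, C4 OH, C2 OAc).
2. Key disconnection: bond C1–C5 is traced back to a bond C1–C6. The five-membered ring (C1–C5) comes by contraction from six-membered ring A (C1–C6) of a cis-decalin, and in the same event cyclohexene ring B (C1, C6–C10) grows to the cycloheptene.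
3. Enabling feature: C5 stands between the quaternary C1 and the oxygenated C6 and has the C4 carbinol on its other side. The contiguous O4/C5/O6 array next to C1 is therefore the retron of a 1,2-shift in an all-cis 4,5,6-triol 5-mesylate.
4. The cis-decalin comes from ring-closing metathesis (ring B), methallylzinc addition to an α-mesyloxy ketone, and syn-dihydroxylation of a C4=C5 enone.
5. The enone comes from a desymmetrising CBS reduction (sets C1 and C2) of a 2,2-dialkylated 5-isopropylcyclohexane-1,3-dione. Ring order: ring A is bought, ring B is closed in step 10, and both are resized in step 11.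

Key step: step 11

Remark: β is the face of ring A that carries the C1 methyl group and α is the opposite face.
Assumption: the propargylated dione and the two compounds made from it are carried as mixtures of epimers at the isopropyl-bearing carbon (C4), because this centre becomes trigonal in step 5.

Step 1
Reactants: 1 5-isopropylcyclohexane-1,3-dione
Product: 2 5-isopropyl-2-methylcyclohexane-1,3-dione
Conditions: MeI, NaOH, H2O/1,4-dioxane, 65 °C
Reagents that add atoms: iodomethane, CI
Why: C-alkylation of the doubly stabilised 1,3-diketone enolate places the future C1 methyl group between the two carbonyl groups, and the enolised product has no stereocentre that matters.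

Step 2
Reactants: 2 5-isopropyl-2-methylcyclohexane-1,3-dione; 3 3-bromoprop-1-yne (propargyl bromide)
Product: 4 2-methyl-2-propargyl-5-isopropylcyclohexane-1,3-dione
Conditions: NaOH, H2O, 25 to 50 °C
Reagents that add atoms: none
Why: A second enolate C-alkylation builds the quaternary carbon (future C1); both diastereomers of 4 keep a mirror plane, and the alkyne serves as an osmium-tolerant mask of the allyl group.

Step 3
Reactants: 4 2-methyl-2-propargyl-5-isopropylcyclohexane-1,3-dione
Product: 5 (2S,3S)-hydroxy ketone
Conditions: (R)-1-methyl-3,3-diphenyltetrahydro-1H,3H-pyrrolo[1,2-c][1,3,2]oxazaborole (20 mol %), catecholborane, toluene, −60 °C; MeOH, aq NaHCO3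
Reagents that add atoms: none
Why: Desymmetrising CBS reduction: the oxazaborolidine binds one of the two enantiotopic carbonyl groups with the quaternary carbon as the large substituent, and hydride enters from the face bearing the smaller methyl group, which should set C2 (S) and thereby C1 (S) with the hydroxyl cis to the propargyl chain.

Step 4
Reactants: 5 (2S,3S)-hydroxy ketone
Product: 6 keto acetate
Conditions: Ac2O, DMAP, pyridine, 25 °C
Reagents that add atoms: acetic anhydride, CC(=O)OC(C)=O
Why: DMAP-catalysed acylation installs the C2 acetate of the target at once, and the β-acyloxy ketone cannot eliminate because the quaternary C1 has no α-hydrogen.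

Step 5
Reactants: 6 keto acetate
Product: 7 C4=C5 enone
Conditions: 2-iodoxybenzoic acid (IBX), DMSO, 70 °C
Reagents that add atoms: none
Why: IBX dehydrogenation through the only possible enol (towards C5) gives the enone, erases the undefined isopropyl-bearing centre and merges both epimers into one compound.

Step 6
Reactants: 7 C4=C5 enone
Product: 8 alkynyl cis-diol
Conditions: K2OsO2(OH)4 (5 mol %), N-methylmorpholine N-oxide, citric acid, t-BuOH/H2O, 25 °C
Reagents that add atoms: N-methylmorpholine N-oxide, C[N+]1([O-])CCOCC1; water, O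
Why: Catalytic OsO4 syn-dihydroxylation (Upjohn conditions, citric acid for an electron-poor alkene) adds both oxygens suprafacially to the β face, opposite the pseudoaxial propargyl chain on C1 and the C2 acetate, which should set C4 (R) and C5 (S), while the terminal alkyne reacts much more slowly.

Step 7
Reactants: 8 alkynyl cis-diol
Product: 9 allyl cis-diol
Conditions: H2 (1 atm), Pd on CaCO3 poisoned with Pb(OAc)2, quinoline, EtOAc, 25 °C
Reagents that add atoms: none
Why: Lindlar semihydrogenation stops at the alkene and unmasks the allyl group now that no osmium reagent follows.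

Step 8
Reactants: 9 allyl cis-diol
Product: 11 α-mesyloxy ketone silyl ether, via hydroxy mesylate 10 (not isolated)
Conditions: MsCl, Et3N, CH2Cl2, −20 °C; then 1-(trimethylsilyl)imidazole, 25 °C
Reagents that add atoms: methanesulfonyl chloride, CS(=O)(=O)Cl; 1-(trimethylsilyl)imidazole, C[Si](C)(C)n1ccnc1
Why: Sulfonylation takes only the secondary C5 hydroxyl, and neutral silyl transfer then caps the tertiary C4 hydroxyl without enolising the ketone, so that O4 cannot act as an electron donor later.

Step 9
Reactants: 11 α-mesyloxy ketone silyl ether; 12 3-bromo-2-methylprop-1-ene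
Product: 13 tertiary carbinol diene
Conditions: 12, Zn, LiCl, THF, 25 °C; then 11, THF, −78 °C; AcOH, −78 °C
Reagents that add atoms: none
Why: 1,2-Addition of an allylic zinc reagent (ester-tolerant, weakly basic, cyclic transition state): in the chair fixed by the equatorial isopropyl group the axial C4 silyl ether blocks the axial trajectory, so equatorial attack should give the axial C6 hydroxyl (R), cis to O5 and O4, with the methallyl chain gauche to the axial allyl group.

Step 10
Reactants: 13 tertiary carbinol diene
Product: 14 cis-decalin hydroxy mesylate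
Conditions: second-generation Grubbs catalyst RuCl2(=CHPh)(PCy3)(H2IMes) (5 mol %), CH2Cl2, 40 °C
Reagents that add atoms: none
Why: Ring-closing metathesis of the monosubstituted and the 1,1-disubstituted alkene closes the unstrained cyclohexene ring B with the trisubstituted C8=C9 bond in place and forms no stereocentre.

Step 11
Reactants: 14 cis-decalin hydroxy mesylate
Product: 17 trans-hydroazulenone aldol, via aluminium alkoxide 15 (not isolated), via silyl ether ketone 16 (not isolated)
Conditions: Et3Al, CH2Cl2, −78 to 0 °C; then 1 M aq HCl, THF, 0 °C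
Reagents that add atoms: none
Why: Et3Al turns the C6 hydroxyl into the diethylaluminium alkoxide 15, whose Lewis-acidic metal also binds the neighbouring mesylate, and as the C5–O bond ionises the antiperiplanar C1–C6 σ-bond migrates to C5 while O6 closes to the ketone (concerted push–pull 1,2-shift). This is a semipinacol (pinacol-type) rearrangement of a vicinal hydroxy sulfonate in its organoaluminium-promoted form, in ring terms the classical hydronaphthalene-to-hydroazulene change. The five-membered ring C1–C5 results from ring A by contraction, C6 being expelled from it, and the seven-membered ring results from ring B by insertion of C5 between C1 and C6, so neither ring is closed by an end-to-end cyclisation. The only new stereocentre, C5, is set by inversion at the mesylate carbon (5β-OMs gives 5α-H) and C1 migrates with retention, so the cis-decalin should deliver the trans-fused hydroazulene. The step needs C1 and not C3, C7 or hydrogen to migrate: the equatorial isopropyl group locks ring A in the chair with the mesylate equatorial, so only the ring bonds C6–C1 and C4–C3 are antiperiplanar, only O6 is a metallated donor because O4 is silylated, the all-cis O4/O5/O6 array rules out epoxide formation, and the C2 acetate is too poor a leaving group for Grob fragmentation. The acidic work-up removes the trimethylsilyl group and leaves the acetate untouched.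

Step 12
Reactants: 17 trans-hydroazulenone aldol
Product: 18 4,6-diol
Conditions: Me4NBH(OAc)3, MeCN/AcOH, −25 °C
Reagents that add atoms: none
Why: Hydroxyl-directed reduction (Evans–Saksena type): the free C4 hydroxyl exchanges an acetate on boron and hydride is delivered within the chelate to the β face of the C6 carbonyl, the face an external hydride would avoid because of the C1 methyl group, which should give the 6α-alcohol (S), anti to O4.

Step 13
Reactants: 18 4,6-diol; 19 4-methoxybenzoyl chloride
Product: 20 CNP0171090.1 (target)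
Conditions: DMAP, Et3N, CH2Cl2, 25 °C
Reagents that add atoms: none
Why: DMAP-catalysed acylation with the acid chloride esterifies only the secondary C6 hydroxyl, since the tertiary C4 hydroxyl is inert under these conditions and no stereocentre is touched.

**Compound list**
1 | 5-isopropylcyclohexane-1,3-dione | CC(C)C1CC(=O)CC(=O)C1 | starting material
2 | 5-isopropyl-2-methylcyclohexane-1,3-dione (enolised, no defined stereocentre) | CC(C)C1CC(=O)C(C)C(=O)C1 | intermediate
3 | 3-bromoprop-1-yne | C#CCBr | starting material
4 | 2-methyl-5-(propan-2-yl)-2-(prop-2-yn-1-yl)cyclohexane-1,3-dione (achiral, cis/trans mixture) | CC(C)C1CC(=O)C(C)(CC#C)C(=O)C1 | intermediate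
5 | (2S,3S)-3-hydroxy-2-methyl-5-(propan-2-yl)-2-(prop-2-yn-1-yl)cyclohexan-1-one (both epimers at ring C5) | O=C1[C@@](C)(CC#C)[C@@H](O)CC(C(C)C)C1 | intermediate
6 | (1S,2S)-2-methyl-3-oxo-5-(propan-2-yl)-2-(prop-2-yn-1-yl)cyclohexyl acetate (both epimers at ring C5) | O=C1[C@@](C)(CC#C)[C@@H](OC(C)=O)CC(C(C)C)C1 | intermediate
7 | (1S,6S)-6-methyl-5-oxo-3-(propan-2-yl)-6-(prop-2-yn-1-yl)cyclohex-3-en-1-yl acetate | O=C1[C@@](C)(CC#C)[C@@H](OC(C)=O)CC(C(C)C)=C1 | intermediate
8 | (1S,3R,4S,6S)-3,4-dihydroxy-6-methyl-5-oxo-3-(propan-2-yl)-6-(prop-2-yn-1-yl)cyclohexyl acetate | O=C1[C@@](C)(CC#C)[C@@H](OC(C)=O)C[C@@](O)(C(C)C)[C@@H]1O | intermediate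
9 | (1S,3R,4S,6S)-3,4-dihydroxy-6-methyl-5-oxo-3-(propan-2-yl)-6-(prop-2-en-1-yl)cyclohexyl acetate | O=C1[C@@](C)(CC=C)[C@@H](OC(C)=O)C[C@@](O)(C(C)C)[C@@H]1O | intermediate
10 | (1S,3R,4S,6S)-3-hydroxy-4-(methanesulfonyloxy)-6-methyl-5-oxo-3-(propan-2-yl)-6-(prop-2-en-1-yl)cyclohexyl acetate | O=C1[C@@](C)(CC=C)[C@@H](OC(C)=O)C[C@@](O)(C(C)C)[C@@H]1OS(C)(=O)=O | intermediate
11 | (1S,3R,4S,6S)-4-(methanesulfonyloxy)-6-methyl-5-oxo-3-(propan-2-yl)-6-(prop-2-en-1-yl)-3-(trimethylsilyloxy)cyclohexyl acetate | O=C1[C@@](C)(CC=C)[C@@H](OC(C)=O)C[C@@](O[Si](C)(C)C)(C(C)C)[C@@H]1OS(C)(=O)=O | intermediate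
12 | 3-bromo-2-methylprop-1-ene | C=C(C)CBr | starting material
13 | (1S,3R,4R,5R,6S)-5-hydroxy-4-(methanesulfonyloxy)-6-methyl-5-(2-methylprop-2-en-1-yl)-3-(propan-2-yl)-6-(prop-2-en-1-yl)-3-(trimethylsilyloxy)cyclohexyl acetate | O[C@]1(CC(C)=C)[C@@](C)(CC=C)[C@@H](OC(C)=O)C[C@@](O[Si](C)(C)C)(C(C)C)[C@@H]1OS(C)(=O)=O | intermediate
14 | (1R,2R,4S,4aS,8aR)-4-acetoxy-8a-hydroxy-4a,7-dimethyl-2-(propan-2-yl)-2-(trimethylsilyloxy)-1,2,3,4,4a,5,8,8a-octahydronaphthalen-1-yl methanesulfonate (cis-decalin) | O[C@]12CC(C)=CC[C@@]1(C)[C@@H](OC(C)=O)C[C@@](O[Si](C)(C)C)(C(C)C)[C@@H]2OS(C)(=O)=O | intermediate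
15 | O-diethylaluminium alkoxide of 14 | CC[Al](CC)O[C@]12CC(C)=CC[C@@]1(C)[C@@H](OC(C)=O)C[C@@](O[Si](C)(C)C)(C(C)C)[C@@H]2OS(C)(=O)=O | intermediate
16 | (1S,3R,3aR,8aR)-6,8a-dimethyl-4-oxo-3-(propan-2-yl)-3-(trimethylsilyloxy)-1,2,3,3a,4,5,8,8a-octahydroazulen-1-yl acetate | O=C1CC(C)=CC[C@@]2(C)[C@@H](OC(C)=O)C[C@@](O[Si](C)(C)C)(C(C)C)[C@H]12 | intermediate
17 | (1S,3R,3aR,8aR)-3-hydroxy-6,8a-dimethyl-4-oxo-3-(propan-2-yl)-1,2,3,3a,4,5,8,8a-octahydroazulen-1-yl acetate | O=C1CC(C)=CC[C@@]2(C)[C@@H](OC(C)=O)C[C@@](O)(C(C)C)[C@H]12 | intermediate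
18 | (1S,3R,3aS,4S,8aR)-3,4-dihydroxy-6,8a-dimethyl-3-(propan-2-yl)-1,2,3,3a,4,5,8,8a-octahydroazulen-1-yl acetate | O[C@H]1CC(C)=CC[C@@]2(C)[C@@H](OC(C)=O)C[C@@](O)(C(C)C)[C@H]12 | intermediate
19 | 4-methoxybenzoyl chloride | COc1ccc(C(=O)Cl)cc1 | starting material
20 | (1S,3R,3aS,4S,8aR)-1-acetoxy-3-hydroxy-6,8a-dimethyl-3-(propan-2-yl)-1,2,3,3a,4,5,8,8a-octahydroazulen-4-yl 4-methoxybenzoate | COc1ccc(C(=O)O[C@H]2CC(C)=CC[C@@]3(C)[C@@H](OC(C)=O)C[C@@](O)(C(C)C)[C@H]23)cc1 | target

Total step count: 13. Longest linear sequence: 13 steps (1 to 20).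

**Steps most likely to fail**

Step 11. The cis-fused ring B may tilt ring A away from the chair that holds the C5–O bond antiperiplanar to C1–C6. Ionisation of the hindered mesylate would then become slow, and silyl transfer between the syn-axial oxygens, elimination or fragmentation could take over.
- The fallback sets out from 13 and comes back at 16.
- The 1,2-shift is run before ring B exists. Et3Al in CH2Cl2 acts on monocyclic 13, whose chair is free of the ring fusion, and the ring contraction should give the cyclopentyl methallyl ketone F1.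
- Ring-closing metathesis of F1 with the second-generation Grubbs catalyst then closes the seven-membered ring directly to 16, which is desilylated to 17 as in the route.

Step 9. Enolisation of the α-mesyloxy ketone, or poor facial selectivity in the addition to the very hindered carbonyl group, would give a carbinol whose two side chains cannot meet in the metathesis.
- The fallback sets out from 11 and comes back at 16.
- NaBH4 in MeOH reduces the ketone to the secondary carbinol F2. Either C6 epimer serves, because C6 becomes trigonal again.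
- Et3Al induces the ring contraction to the cyclopentanecarbaldehyde F3.
- 2-Methylallylzinc bromide adds to this unhindered aldehyde to give the homoallylic alcohol F4.
- Metathesis closes the cycloheptenol F5, and Dess–Martin periodinane oxidises it to 16.

Step 6. Possible problems are sluggish osmylation of the hindered, electron-poor trisubstituted alkene, competing oxidation of the alkyne, or poor facial selectivity.
- The fallback sets out from 7 and comes back at 8, and it brings in the two oxygens one after the other.
- t-BuOOH/DBU (Weitz–Scheffer epoxidation, again opposite the propargyl chain) gives the epoxy ketone F6.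
- PhSeSePh/NaBH4/AcOH opens it reductively at C5 to the aldol F7.
- Me3SiOTf/Et3N gives the bis-silylated enol ether F8.
- Rubottom oxidation with dimethyldioxirane follows, then methanolic HCl to strip both silyl groups, then brief contact with Et3N to let the C5 carbinol settle in the equatorial position. This leads to 8.

**Further compounds**
F1 | step 11 | cyclopentyl methallyl ketone (carotane 1R,2S,4R,5R): 2-acetoxy-1-allyl-1-methyl-5-(3-methylbut-3-enoyl)-4-isopropyl-4-(trimethylsilyloxy)cyclopentane | C=C(C)CC(=O)[C@@H]1[C@@](C)(CC=C)[C@@H](OC(C)=O)C[C@@]1(O[Si](C)(C)C)C(C)C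
F2 | step 9 | secondary carbinol from reduction of 11 (axial 6β-OH drawn, either epimer serves) | O[C@@H]1[C@@](C)(CC=C)[C@@H](OC(C)=O)C[C@@](O[Si](C)(C)C)(C(C)C)[C@@H]1OS(C)(=O)=O
F3 | step 9 | cyclopentanecarbaldehyde (carotane 1R,2S,4R,5R) | O=C[C@@H]1[C@@](C)(CC=C)[C@@H](OC(C)=O)C[C@@]1(O[Si](C)(C)C)C(C)C
F4 | step 9 | homoallylic alcohol from methallylation of F3 (C6 epimers) | C=C(C)CC(O)[C@@H]1[C@@](C)(CC=C)[C@@H](OC(C)=O)C[C@@]1(O[Si](C)(C)C)C(C)C
F5 | step 9 | trans-hydroazulene C6 alcohol, O4 silyl ether (C6 epimers) | OC1CC(C)=CC[C@@]2(C)[C@@H](OC(C)=O)C[C@@](O[Si](C)(C)C)(C(C)C)[C@H]12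
F6 | step 6 | 4β,5β-epoxy ketone from 7 | O=C1[C@@](C)(CC#C)[C@@H](OC(C)=O)C[C@]2(C(C)C)O[C@H]12
F7 | step 6 | 4β-hydroxy ketone (aldol) | O=C1[C@@](C)(CC#C)[C@@H](OC(C)=O)C[C@@](O)(C(C)C)C1
F8 | step 6 | C5=C6 trimethylsilyl enol ether of F7 with O4 trimethylsilyl ether | C[Si](C)(C)OC1=C[C@](O[Si](C)(C)C)(C(C)C)C[C@H](OC(C)=O)[C@]1(C)CC#C
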